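**Plan**
- Retrosynthesis: the two benzyl ethers on ring B come off last. Ring C is then cut at C2=C3 (Wittig transform), then at C3–C4 (ylide acylation) and at O1–C2 (phenol esterification).
- Enabling feature: C2=C3 is an enol-ether double bond lying between the ring oxygen O1 and the C4 ketone, and C3 carries a methoxy group. C3 can therefore arrive as the methoxy-bearing carbon of an acyl phosphorus ylide, and C2 as the carbonyl carbon of a ring B aroyl ester on the ortho oxygen of ring A.
- Ring A is a tetramethoxybenzene whose two free positions receive the phenolic oxygen (future O1) and a one-carbon unit (future C4).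
- Forward: ring A is hydroxylated and ortho-formylated, the benzylated ring B acid chloride is attached as the aryl ester, and the aldehyde is oxidised. The derived acid chloride acylates Ph3P=CHOMe, ring C closes by ester-carbonyl Wittig olefination, and hydrogenolysis frees the 3',5'-diol.
- Stereochemistry: the target is achiral and its only new double bond is endocyclic, so nothing has to be controlled.

Key step: step 10

Assumption: the three building blocks that enter without a precursor (in steps 1, 3 and 9) are bought; all reagents are standard catalogue items.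

Step 1
Reactants: 1 1,2,3,4-tetramethoxybenzene
Product: 4 2,3,4,5-tetramethoxyphenol, via aryllithium 2 (not isolated), via lithium aryl(trimethoxy)borate 3 (not isolated)
Conditions: n-BuLi, TMEDA, THF, 0 °C; B(OMe)3, −78 °C → rt; AcOH, H2O2 (30% aq), 0 °C → rt
Reagents that add atoms: hydrogen peroxide, OO
Why: Methoxy-directed ortho-lithiation (the two ring hydrogens are equivalent, so only one aryllithium can form), trapping with B(OMe)3 and peroxide-induced aryl shift from boron to oxygen make up a standard lithiation–borylation–oxidation route to phenols, and the weakly acidic medium spares the oxidation-prone product.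

Step 2
Reactants: 4 2,3,4,5-tetramethoxyphenol
Product: 5 2-hydroxy-3,4,5,6-tetramethoxybenzaldehyde
Conditions: MgCl2, Et3N, (CH2O)n, MeCN, reflux, N2
Reagents that add atoms: paraformaldehyde (as formaldehyde), C=O
Why: Magnesium-phenoxide-directed ortho-formylation (Casnati–Skattebøl reaction) delivers formaldehyde through a chelated transition state to the only unsubstituted ring carbon, ortho to the hydroxyl, and a second formaldehyde takes up hydride to give the aldehyde.

Step 3
Reactants: 6 3,5-dihydroxy-4-methoxybenzoic acid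
Product: 7 benzyl 3,5-bis(benzyloxy)-4-methoxybenzoate
Conditions: BnBr, K2CO3, DMF, 60 °C
Reagents that add atoms: benzyl bromide, BrCc1ccccc1
Why: Williamson alkylation of both phenoxides and of the carboxylate with excess benzyl bromide gives the fully benzylated ester in one operation, the 4-methoxy group being inert.

Step 4
Reactants: 7 benzyl 3,5-bis(benzyloxy)-4-methoxybenzoate
Product: 8 3,5-bis(benzyloxy)-4-methoxybenzoic acid
Conditions: KOH, THF/MeOH/H2O, 60 °C; then HCl (aq)
Reagents that add atoms: potassium hydroxide, [K+].[OH-]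
Why: Saponification of the benzyl ester by acyl–oxygen cleavage leaves the benzyl aryl ethers untouched and gives the acid on acidification.

Step 5
Reactants: 8 3,5-bis(benzyloxy)-4-methoxybenzoic acid
Product: 9 3,5-bis(benzyloxy)-4-methoxybenzoyl chloride
Conditions: (COCl)2, DMF (cat.), CH2Cl2, 0 °C → rt
Reagents that add atoms: oxalyl chloride, O=C(Cl)C(Cl)=O
Why: Chloroiminium-catalysed conversion of a carboxylic acid to its chloride with oxalyl chloride gives only gaseous by-products, and benzyl and methyl aryl ethers tolerate the conditions.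

Step 6
Reactants: 5 2-hydroxy-3,4,5,6-tetramethoxybenzaldehyde; 9 3,5-bis(benzyloxy)-4-methoxybenzoyl chloride
Product: 10 2-formyl-3,4,5,6-tetramethoxyphenyl 3,5-bis(benzyloxy)-4-methoxybenzoate
Conditions: Et3N, DMAP (cat.), CH2Cl2, 0 °C → rt
Reagents that add atoms: none
Why: O-acylation of a phenol by an acid chloride under nucleophilic catalysis by DMAP is strong enough to esterify the hydrogen-bonded, flanked phenol, and the aldehyde does not react.

Step 7
Reactants: 10 2-formyl-3,4,5,6-tetramethoxyphenyl 3,5-bis(benzyloxy)-4-methoxybenzoate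
Product: 11 2-{[3,5-bis(benzyloxy)-4-methoxybenzoyl]oxy}-3,4,5,6-tetramethoxybenzoic acid
Conditions: NaClO2, NaH2PO4, 2-methyl-2-butene, t-BuOH/THF/H2O, 0 °C → rt
Reagents that add atoms: NaClO2 (sodium chlorite), [Na+].[O-]Cl=O
Why: Pinnick oxidation converts the aldehyde to the acid at about pH 4, where the aryl ester and benzyl ethers are stable, and 2-methyl-2-butene traps the hypochlorous acid that would otherwise chlorinate ring B.

Step 8
Reactants: 11 2-{[3,5-bis(benzyloxy)-4-methoxybenzoyl]oxy}-3,4,5,6-tetramethoxybenzoic acid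
Product: 12 2-(chlorocarbonyl)-3,4,5,6-tetramethoxyphenyl 3,5-bis(benzyloxy)-4-methoxybenzoate
Conditions: (COCl)2, DMF (cat.), CH2Cl2, 0 °C → rt; volatiles removed, used crude
Reagents that add atoms: oxalyl chloride, O=C(Cl)C(Cl)=O
Why: Oxalyl chloride with catalytic DMF turns the acid into its chloride under conditions known to leave ortho-acyloxy groups (as in O-acylsalicyloyl chlorides) and aryl ethers intact.

Step 9
Reactants: 12 2-(chlorocarbonyl)-3,4,5,6-tetramethoxyphenyl 3,5-bis(benzyloxy)-4-methoxybenzoate; 13 (methoxymethyl)triphenylphosphonium chloride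
Product: 16 2,3,4,5-tetramethoxy-6-[2-methoxy-2-(triphenylphosphoranylidene)acetyl]phenyl 3,5-bis(benzyloxy)-4-methoxybenzoate, via (methoxymethylene)triphenylphosphorane 14 (not isolated), via α-methoxy-β-oxophosphonium chloride 15 (not isolated)
Conditions: 13 (2.2 equiv), n-BuLi (2.1 equiv), THF, 0 °C; added slowly to 12, THF, −78 °C → 0 °C; filtered from precipitated salt, concentrated below 25 °C
Reagents that add atoms: none
Why: C-acylation of a non-stabilised phosphonium ylide by an acid chloride followed by transylidation: one equivalent of 14 attacks the acid chloride, by far the most electrophilic carbonyl present, to give salt 15, which the second equivalent deprotonates because the acyl-stabilised ylide 16 is much the weaker base, while slow addition of the ylide to 12 at −78 °C keeps free ylide away from the aryl ester.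

Step 10
Reactants: 16 2,3,4,5-tetramethoxy-6-[2-methoxy-2-(triphenylphosphoranylidene)acetyl]phenyl 3,5-bis(benzyloxy)-4-methoxybenzoate
Product: 17 3',5'-bis(benzyloxy)-3,5,6,7,8,4'-hexamethoxyflavone (2-[3,5-bis(benzyloxy)-4-methoxyphenyl]-3,5,6,7,8-pentamethoxy-4H-chromen-4-one)
Conditions: toluene (0.02 M), reflux (110 °C), N2
Reagents that add atoms: none
Why: Proposed new method: on heating, the methoxy-bearing ylide carbon (future C3) should add to the carbonyl carbon of the neighbouring aryl ester (future C2), the carbonyl oxygen bonds to phosphorus in a four-centre arrangement, and cycloreversion expels Ph3P=O and leaves the C2=C3 enol-ether bond inside the new pyranone; a stepwise course through aroyl transfer to carbon and re-addition of the ring A phenoxide would end at the same product. The closest known reaction type is the intramolecular ester-carbonyl Wittig olefination of (2-acyloxybenzoyl)methylenetriphenylphosphoranes to chromones and flavones, which has not been shown for an ylide carbon bearing an alkoxy group. Ring C closes in a 6-exo-trig mode, the attacked C=O being exocyclic to the forming six-membered ring. No stereocentre is created and the new double bond is endocyclic, so no geometry needs control. The step needs the ylide to choose the one ester carbonyl over bimolecular reaction: the ortho tether places only that carbonyl within reach, high dilution suppresses intermolecular paths, the π-donating methoxy group on the ylide carbon should raise the nucleophilicity of the otherwise sluggish acyl-stabilised ylide, and a phenolic ester is a better acceptor than an alkyl ester.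

Step 11
Reactants: 17 3',5'-bis(benzyloxy)-3,5,6,7,8,4'-hexamethoxyflavone
Product: 18 3',5'-dihydroxy-3,5,6,7,8,4'-hexamethoxyflavone
Conditions: H2 (1 atm), Pd/C (10%), EtOAc/MeOH, rt
Reagents that add atoms: none
Why: Hydrogenolysis of the two benzyl aryl ethers over palladium proceeds at ambient pressure, whereas the methyl ethers and the tetrasubstituted, vinylogous-ester C2=C3 bond of the chromone are not reduced under these conditions.

**Compound list**
1 | 1,2,3,4-tetramethoxybenzene | COc1ccc(OC)c(OC)c1OC | starting material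
2 | (2,3,4,5-tetramethoxyphenyl)lithium | [Li]c1cc(OC)c(OC)c(OC)c1OC | intermediate
3 | lithium trimethoxy(2,3,4,5-tetramethoxyphenyl)borate | [Li+].CO[B-](OC)(OC)c1cc(OC)c(OC)c(OC)c1OC | intermediate
4 | 2,3,4,5-tetramethoxyphenol | COc1cc(O)c(OC)c(OC)c1OC | intermediate
5 | 2-hydroxy-3,4,5,6-tetramethoxybenzaldehyde | COc1c(O)c(C=O)c(OC)c(OC)c1OC | intermediate
6 | 3,5-dihydroxy-4-methoxybenzoic acid | COc1c(O)cc(C(=O)O)cc1O | starting material
7 | benzyl 3,5-bis(benzyloxy)-4-methoxybenzoate | COc1c(OCc2ccccc2)cc(C(=O)OCc2ccccc2)cc1OCc1ccccc1 | intermediate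
8 | 3,5-bis(benzyloxy)-4-methoxybenzoic acid | COc1c(OCc2ccccc2)cc(C(=O)O)cc1OCc1ccccc1 | intermediate
9 | 3,5-bis(benzyloxy)-4-methoxybenzoyl chloride | COc1c(OCc2ccccc2)cc(C(=O)Cl)cc1OCc1ccccc1 | intermediate
10 | 2-formyl-3,4,5,6-tetramethoxyphenyl 3,5-bis(benzyloxy)-4-methoxybenzoate | COc1c(OCc2ccccc2)cc(C(=O)Oc2c(C=O)c(OC)c(OC)c(OC)c2OC)cc1OCc1ccccc1 | intermediate
11 | 2-{[3,5-bis(benzyloxy)-4-methoxybenzoyl]oxy}-3,4,5,6-tetramethoxybenzoic acid | COc1c(OCc2ccccc2)cc(C(=O)Oc2c(C(=O)O)c(OC)c(OC)c(OC)c2OC)cc1OCc1ccccc1 | intermediate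
12 | 2-(chlorocarbonyl)-3,4,5,6-tetramethoxyphenyl 3,5-bis(benzyloxy)-4-methoxybenzoate | COc1c(OCc2ccccc2)cc(C(=O)Oc2c(C(Cl)=O)c(OC)c(OC)c(OC)c2OC)cc1OCc1ccccc1 | intermediate
13 | (methoxymethyl)triphenylphosphonium chloride | COC[P+](c1ccccc1)(c1ccccc1)c1ccccc1.[Cl-] | starting material
14 | (methoxymethylene)triphenylphosphorane | COC=P(c1ccccc1)(c1ccccc1)c1ccccc1 | intermediate
15 | {2-[2-{[3,5-bis(benzyloxy)-4-methoxybenzoyl]oxy}-3,4,5,6-tetramethoxyphenyl]-1-methoxy-2-oxoethyl}triphenylphosphonium chloride (racemic) | COC(C(=O)c1c(OC)c(OC)c(OC)c(OC)c1OC(=O)c1cc(OCc2ccccc2)c(OC)c(OCc2ccccc2)c1)[P+](c1ccccc1)(c1ccccc1)c1ccccc1.[Cl-] | intermediate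
16 | 2,3,4,5-tetramethoxy-6-[2-methoxy-2-(triphenylphosphoranylidene)acetyl]phenyl 3,5-bis(benzyloxy)-4-methoxybenzoate | COC(C(=O)c1c(OC)c(OC)c(OC)c(OC)c1OC(=O)c1cc(OCc2ccccc2)c(OC)c(OCc2ccccc2)c1)=P(c1ccccc1)(c1ccccc1)c1ccccc1 | intermediate
17 | 3',5'-bis(benzyloxy)-3,5,6,7,8,4'-hexamethoxyflavone | COc1c(OCc2ccccc2)cc(-c2oc3c(OC)c(OC)c(OC)c(OC)c3c(=O)c2OC)cc1OCc1ccccc1 | intermediate
18 | 3',5'-dihydroxy-3,5,6,7,8,4'-hexamethoxyflavone | COc1c(O)cc(-c2oc3c(OC)c(OC)c(OC)c(OC)c3c(=O)c2OC)cc1O | target

**Step count and risks**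
Total steps: 11. Longest linear sequence: 9 steps (steps 3–11, from 6 to 18); the ring A branch from 1 reaches the target in 8 steps (steps 1, 2, 6–11).

Most likely to fail:

1. Step 10. The acyl-stabilised ylide may add too slowly to the ester carbonyl to build a tetrasubstituted enol-ether bond next to two ortho-substituted rings. Prolonged heating could then lead to aroyl transfer without loss of Ph3P=O, or to thermal breakdown of the ylide. The fallback uses known chemistry, sets out from 4 (with 9) and rejoins at 17. Phenol 4 is C-acylated at its free ortho position with methoxyacetic acid in BF3·OEt2 (Friedel–Crafts/Fries-type ortho-acylation) to 1-(2-hydroxy-3,4,5,6-tetramethoxyphenyl)-2-methoxyethan-1-one F1. Esterification with 9 (Et3N, DMAP, CH2Cl2) gives 2-(methoxyacetyl)-3,4,5,6-tetramethoxyphenyl 3,5-bis(benzyloxy)-4-methoxybenzoate F2. Baker–Venkataraman rearrangement (KOH, pyridine, 50 °C) moves the aroyl group to the methoxy-bearing carbon and gives 1-[3,5-bis(benzyloxy)-4-methoxyphenyl]-3-(2-hydroxy-3,4,5,6-tetramethoxyphenyl)-2-methoxypropane-1,3-dione F3. Cyclodehydration (NaOAc, AcOH, reflux) closes ring C to 17.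

2. Step 9. The non-stabilised ylide may attack the unhindered aryl ester carbonyl in competition with the doubly ortho-substituted acid chloride, which would cleave the ring B acyl group. Acylation at the hindered acid chloride may also stall. The fallback sets out from 5 and rejoins at 16; it installs the aryl ester only after the ylide has been made. Aldehyde 5 is O-allylated (allyl bromide, K2CO3, DMF) to 2-(allyloxy)-3,4,5,6-tetramethoxybenzaldehyde F4. This is oxidised (NaClO2, NaH2PO4, 2-methyl-2-butene) to 2-(allyloxy)-3,4,5,6-tetramethoxybenzoic acid F5 and converted ((COCl)2, cat. DMF) into 2-(allyloxy)-3,4,5,6-tetramethoxybenzoyl chloride F6. Acylation of two equivalents of 14 under the conditions of step 9 passes through {2-[2-(allyloxy)-3,4,5,6-tetramethoxyphenyl]-1-methoxy-2-oxoethyl}triphenylphosphonium chloride F7 (not isolated) and gives 1-[2-(allyloxy)-3,4,5,6-tetramethoxyphenyl]-2-methoxy-2-(triphenylphosphoranylidene)ethan-1-one F8. Deallylation (Pd(PPh3)4 cat., morpholine, THF, rt) frees 1-(2-hydroxy-3,4,5,6-tetramethoxyphenyl)-2-methoxy-2-(triphenylphosphoranylidene)ethan-1-one F9. Its phenol is aroylated with 9 (pyridine, CH2Cl2, 0 °C) to give 16; the fully substituted ylide carbon cannot be acylated productively.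

3. Step 2. Formylation at a carbon flanked by hydroxyl and methoxy may remain incomplete, and the electron-rich magnesium phenoxide may be oxidised by air towards a quinone during the long reflux. The fallback sets out from 4 and rejoins at 5. O-Methylation (MeI, K2CO3, acetone) gives pentamethoxybenzene F10. Rieche formylation (Cl2CHOMe, TiCl4, CH2Cl2, 0 °C) at the single ring hydrogen gives pentamethoxybenzaldehyde F11. BCl3 (1 equiv, CH2Cl2, −78 → 0 °C) then cleaves just one methoxy group ortho to the carbonyl through the boron chelate and returns 5.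

**Further compounds**
F1 | step 10 | 1-(2-hydroxy-3,4,5,6-tetramethoxyphenyl)-2-methoxyethan-1-one | COCC(=O)c1c(O)c(OC)c(OC)c(OC)c1OC
F2 | step 10 | 2-(methoxyacetyl)-3,4,5,6-tetramethoxyphenyl 3,5-bis(benzyloxy)-4-methoxybenzoate | COCC(=O)c1c(OC)c(OC)c(OC)c(OC)c1OC(=O)c1cc(OCc2ccccc2)c(OC)c(OCc2ccccc2)c1
F3 | step 10 | 1-[3,5-bis(benzyloxy)-4-methoxyphenyl]-3-(2-hydroxy-3,4,5,6-tetramethoxyphenyl)-2-methoxypropane-1,3-dione (racemic) | COC(C(=O)c1cc(OCc2ccccc2)c(OC)c(OCc2ccccc2)c1)C(=O)c1c(O)c(OC)c(OC)c(OC)c1OC
F4 | step 9 | 2-(allyloxy)-3,4,5,6-tetramethoxybenzaldehyde | C=CCOc1c(C=O)c(OC)c(OC)c(OC)c1OC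
F5 | step 9 | 2-(allyloxy)-3,4,5,6-tetramethoxybenzoic acid | C=CCOc1c(C(=O)O)c(OC)c(OC)c(OC)c1OC
F6 | step 9 | 2-(allyloxy)-3,4,5,6-tetramethoxybenzoyl chloride | C=CCOc1c(C(Cl)=O)c(OC)c(OC)c(OC)c1OC
F7 | step 9 | {2-[2-(allyloxy)-3,4,5,6-tetramethoxyphenyl]-1-methoxy-2-oxoethyl}triphenylphosphonium chloride (racemic) | C=CCOc1c(C(=O)C(OC)[P+](c2ccccc2)(c2ccccc2)c2ccccc2)c(OC)c(OC)c(OC)c1OC.[Cl-]
F8 | step 9 | 1-[2-(allyloxy)-3,4,5,6-tetramethoxyphenyl]-2-methoxy-2-(triphenylphosphoranylidene)ethan-1-one | C=CCOc1c(C(=O)C(OC)=P(c2ccccc2)(c2ccccc2)c2ccccc2)c(OC)c(OC)c(OC)c1OC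
F9 | step 9 | 1-(2-hydroxy-3,4,5,6-tetramethoxyphenyl)-2-methoxy-2-(triphenylphosphoranylidene)ethan-1-one | COC(C(=O)c1c(O)c(OC)c(OC)c(OC)c1OC)=P(c1ccccc1)(c1ccccc1)c1ccccc1
F10 | step 2 | pentamethoxybenzene | COc1cc(OC)c(OC)c(OC)c1OC
F11 | step 2 | pentamethoxybenzaldehyde | COc1c(OC)c(OC)c(C=O)c(OC)c1OC
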